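## Retrosynthetic overview

1. Target 27 is cut at the ester C–O bond into the syn-1,3-diol 18 and the silyl-protected (Z)-2-(hydroxymethyl)but-2-enoic acid 24, which is made from crotonaldehyde by α-iodination, reduction, silylation and iodine–lithium exchange/CO2.
2. Diol 18 comes from β-hydroxy ketone 17 by chelation-controlled reduction, which sets C1 (the carbinol carbon). The C1–aryl bond comes from Weinreb amide 13 and the Grignard reagent of 4-bromo-1,2-dimethoxybenzene.
3. The strategy rests on C2 (the branched carbon) and its CH2–CH=CH–aryl chain (C4, C5, C6). C5=C6 lies γ,δ to the C1 carbon, the pattern of an ester enolate Claisen rearrangement. Acid 12 is therefore traced to (R)-1-(4-methoxyphenyl)allyl 3-silyloxypropanoate 9, and the shift forms C2–C4, the E C5=C6 bond and the C2 stereocentre.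
4. Ester 9 is assembled from 4-methoxybenzaldehyde and vinylmagnesium bromide (with lipase resolution) and from methyl 3-hydroxypropanoate.
5. No ring is formed at any point: both benzene rings are bought, and the six-membered chair of the key step exists only in its transition state.

Key step: step 7

Remark: the lipase is assumed to acylate the (R)-alcohol (aryl as the large group, vinyl as the medium group), so the acetate, not the recovered alcohol, carries the configuration needed for 9.

## Route

Step 1
Reactants: 1 4-methoxybenzaldehyde; 2 vinylmagnesium bromide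
Product: 3 rac-1-(4-methoxyphenyl)prop-2-en-1-ol
Conditions: THF, 0 °C; sat. aq. NH4Cl
Reagents that add atoms: none
Why: Grignard 1,2-addition to a non-enolisable aromatic aldehyde is dependable; the carbinol centre forms racemic and is resolved in step 2.

Step 2
Reactants: 3 rac-1-(4-methoxyphenyl)prop-2-en-1-ol
Product: 4 (1R)-1-(4-methoxyphenyl)prop-2-en-1-yl acetate
Conditions: immobilised Candida antarctica lipase B, vinyl acetate, hexane–t-BuOMe, 30 °C, stopped just short of half conversion
Reagents that add atoms: vinyl acetate, C=COC(C)=O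
Why: Lipase-catalysed kinetic resolution by irreversible transesterification should acylate only the (R)-alcohol, and the neutral, non-polar medium should keep the ionisable 4-methoxybenzylic acetate intact.

Step 3
Reactants: 4 (1R)-1-(4-methoxyphenyl)prop-2-en-1-yl acetate
Product: 5 (1R)-1-(4-methoxyphenyl)prop-2-en-1-ol
Conditions: K2CO3 (cat.), MeOH, 0 °C
Reagents that add atoms: none
Why: Base-catalysed transesterification (methanolysis) cleaves the acyl–oxygen bond, so the carbinol C–O bond and its (R) configuration are untouched, and basic conditions suppress ionisation.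

Step 4
Reactants: 6 methyl 3-hydroxypropanoate
Product: 7 methyl 3-[(triisopropylsilyl)oxy]propanoate
Conditions: i-Pr3SiCl, imidazole, DMF, rt
Reagents that add atoms: chlorotriisopropylsilane, CC(C)[Si](Cl)(C(C)C)C(C)C
Why: Imidazole-promoted silylation of a primary alcohol; the bulky, non-chelating and poorly leaving triisopropylsilyl ether is chosen for the enolate chemistry of step 7.

Step 5
Reactants: 7 methyl 3-[(triisopropylsilyl)oxy]propanoate
Product: 8 3-[(triisopropylsilyl)oxy]propanoic acid
Conditions: LiOH·H2O, THF–H2O, 0 °C → rt; then 1 M HCl to pH 4 at 0 °C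
Reagents that add atoms: lithium hydroxide, [Li+].[OH-]
Why: Saponification of an unhindered methyl ester proceeds at low temperature, where retro-Michael loss of silyloxide is slow and the silyl ether survives.

Step 6
Reactants: 5 (1R)-1-(4-methoxyphenyl)prop-2-en-1-ol; 8 3-[(triisopropylsilyl)oxy]propanoic acid
Product: 9 (1R)-1-(4-methoxyphenyl)prop-2-en-1-yl 3-[(triisopropylsilyl)oxy]propanoate
Conditions: DCC, 4-(dimethylamino)pyridine (cat.), CH2Cl2, 0 °C → rt; chromatography on Et3N-deactivated silica
Reagents that add atoms: none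
Why: Steglich esterification acylates the hydroxyl oxygen without breaking the carbinol C–O bond, so the (R) centre is retained, and the acid-free handling avoids 1,3-acyloxy shift of the product.

Step 7
Reactants: 9 (1R)-1-(4-methoxyphenyl)prop-2-en-1-yl 3-[(triisopropylsilyl)oxy]propanoate
Product: 12 (2R,4E)-5-(4-methoxyphenyl)-2-{[(triisopropylsilyl)oxy]methyl}pent-4-enoic acid, via silyl ketene acetal 10 (not isolated), via trimethylsilyl ester 11 (not isolated)
Conditions: LiN(i-Pr)2, Me3SiCl–Et3N (premixed, present before the ester), THF–DMPU, −95 → −78 °C, then → 20 °C; dilute aq. citric acid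
Reagents that add atoms: none
Why: LiN(i-Pr)2 removes an α-proton of the propanoate and the enolate is silylated at once by the Me3SiCl already present, which in THF–DMPU should give mainly the (Z)-ketene acetal 10 (CH2OSi cis to OSiMe3) and leaves the enolate no time to expel silyloxide. Ketene acetal 10 then undergoes a concerted suprafacial [3,3]-sigmatropic shift, the Ireland–Claisen rearrangement of a secondary allylic ester, which is the closest known reaction type and a direct precedent class. No ring is closed: the six-membered array exists only in the transition state, and the allylic C–O bond breaks as the C2–C4 bond forms. In the chair transition state the 4-methoxyphenyl group on the carbinol carbon and the CH2OSi group on the ketene acetal terminus both sit equatorial, so the (R) carbinol centre is exchanged for the (2R) centre and the new C5=C6 bond is E and conjugated to the anisyl ring. The step needs one ketene acetal geometry and a rearrangement faster than ionisation of the 4-methoxybenzylic C–O bond; the dipolar cosolvent together with the bulky non-chelating silyl ether should secure the first, and the electron-rich aryl group, which lets the shift run at or below room temperature under basic aprotic conditions, should secure the second.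

Step 8
Reactants: 12 (2R,4E)-5-(4-methoxyphenyl)-2-{[(triisopropylsilyl)oxy]methyl}pent-4-enoic acid
Product: 13 (2R,4E)-N-methoxy-5-(4-methoxyphenyl)-N-methyl-2-{[(triisopropylsilyl)oxy]methyl}pent-4-enamide
Conditions: MeNHOMe·HCl, EDC·HCl, 1-hydroxybenzotriazole, N-methylmorpholine, CH2Cl2, 0 °C → rt
Reagents that add atoms: N,O-dimethylhydroxylamine hydrochloride, CNOC.Cl
Why: Carbodiimide amide coupling through the hydroxybenzotriazole ester is mild enough that the α-stereocentre should not enolise, and it gives the Weinreb amide needed for a clean ketone synthesis.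

Step 9
Reactants: 13 (2R,4E)-N-methoxy-5-(4-methoxyphenyl)-N-methyl-2-{[(triisopropylsilyl)oxy]methyl}pent-4-enamide; 14 4-bromo-1,2-dimethoxybenzene
Product: 16 (2R,4E)-1-(3,4-dimethoxyphenyl)-5-(4-methoxyphenyl)-2-{[(triisopropylsilyl)oxy]methyl}pent-4-en-1-one, via aryl Grignard reagent 15 (not isolated)
Conditions: 14, Mg, THF, 20–40 °C; then 13, THF, −10 → 0 °C; sat. aq. NH4Cl
Reagents that add atoms: none
Why: Weinreb ketone synthesis: the magnesium-chelated tetrahedral adduct stops over-addition and releases the enolisable ketone only on quench, so C2 should keep its configuration.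

Step 10
Reactants: 16 (2R,4E)-1-(3,4-dimethoxyphenyl)-5-(4-methoxyphenyl)-2-{[(triisopropylsilyl)oxy]methyl}pent-4-en-1-one
Product: 17 (2R,4E)-1-(3,4-dimethoxyphenyl)-2-(hydroxymethyl)-5-(4-methoxyphenyl)pent-4-en-1-one
Conditions: HF·pyridine, pyridine, THF, 0 °C → rt
Reagents that add atoms: none
Why: Fluoride-mediated desilylation under buffered, weakly acidic conditions frees the primary hydroxyl without the basic medium that would epimerise C2 or trigger retro-aldol or dehydration of the β-hydroxy ketone.

Step 11
Reactants: 17 (2R,4E)-1-(3,4-dimethoxyphenyl)-2-(hydroxymethyl)-5-(4-methoxyphenyl)pent-4-en-1-one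
Product: 18 (1S,2R)-1-(3,4-dimethoxyphenyl)-2-[(2E)-3-(4-methoxyphenyl)prop-2-en-1-yl]propane-1,3-diol
Conditions: Zn(BH4)2, Et2O, −20 → 0 °C; sat. aq. NH4Cl
Reagents that add atoms: none
Why: Chelation-controlled reduction: zinc bridges the ketone oxygen and the primary hydroxyl in a six-membered chelate and hydride should enter anti to the C2 allylic chain, giving the (1S) carbinol, that is the syn diol.

Step 12
Reactants: 19 (E)-but-2-enal (crotonaldehyde)
Product: 20 (2Z)-2-iodobut-2-enal
Conditions: I2, K2CO3, 4-(dimethylamino)pyridine (cat.), THF–H2O, rt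
Reagents that add atoms: iodine, II
Why: α-Iodination of an enal by conjugate addition of the amine catalyst, iodination of the enolate and elimination should give the thermodynamically preferred isomer with methyl cis to iodine.

Step 13
Reactants: 20 (2Z)-2-iodobut-2-enal
Product: 21 (2Z)-2-iodobut-2-en-1-ol
Conditions: NaBH4, MeOH, 0 °C
Reagents that add atoms: none
Why: Borohydride 1,2-reduction of the aldehyde leaves the vinyl iodide and its geometry untouched.

Step 14
Reactants: 21 (2Z)-2-iodobut-2-en-1-ol
Product: 22 tert-butyl{[(2Z)-2-iodobut-2-en-1-yl]oxy}dimethylsilane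
Conditions: t-BuMe2SiCl, imidazole, CH2Cl2, rt
Reagents that add atoms: tert-butyldimethylsilyl chloride, CC(C)(C)[Si](C)(C)Cl
Why: Standard silylation of a primary allylic alcohol masks the hydroxyl for the organolithium step and for the esterification.

Step 15
Reactants: 22 tert-butyl{[(2Z)-2-iodobut-2-en-1-yl]oxy}dimethylsilane
Product: 24 (2Z)-2-({[tert-butyl(dimethyl)silyl]oxy}methyl)but-2-enoic acid, via vinyllithium 23 (not isolated)
Conditions: t-BuLi (2 equiv), Et2O, −78 °C; CO2, −78 °C → rt; 1 M HCl to pH 4 at 0 °C
Reagents that add atoms: carbon dioxide, O=C=O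
Why: Iodine–lithium exchange and carboxylation both proceed with retention at the sp2 carbon, so methyl cis to iodine becomes methyl cis to the carboxyl group, the Z geometry of the target acyl unit.

Step 16
Reactants: 18 (1S,2R)-1-(3,4-dimethoxyphenyl)-2-[(2E)-3-(4-methoxyphenyl)prop-2-en-1-yl]propane-1,3-diol; 24 (2Z)-2-({[tert-butyl(dimethyl)silyl]oxy}methyl)but-2-enoic acid
Product: 26 (2R,4E)-2-[(S)-(3,4-dimethoxyphenyl)(hydroxy)methyl]-5-(4-methoxyphenyl)pent-4-en-1-yl (2Z)-2-({[tert-butyl(dimethyl)silyl]oxy}methyl)but-2-enoate, via mixed anhydride 25 (not isolated)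
Conditions: 24, 2,4,6-trichlorobenzoyl chloride, Et3N, toluene, rt; then 18, toluene, 20 → 50 °C
Reagents that add atoms: none
Why: Yamaguchi esterification through the hindered mixed anhydride should acylate the primary hydroxyl ahead of the secondary benzylic one, and leaving out a nucleophilic catalyst avoids addition–elimination isomerisation of the Z acyl unit.

Step 17
Reactants: 26 (2R,4E)-2-[(S)-(3,4-dimethoxyphenyl)(hydroxy)methyl]-5-(4-methoxyphenyl)pent-4-en-1-yl (2Z)-2-({[tert-butyl(dimethyl)silyl]oxy}methyl)but-2-enoate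
Product: 27 (2R,4E)-2-[(S)-(3,4-dimethoxyphenyl)(hydroxy)methyl]-5-(4-methoxyphenyl)pent-4-en-1-yl (2Z)-2-(hydroxymethyl)but-2-enoate (CNP0280662.1)
Conditions: Bu4NF, AcOH (1:1), THF, 0 °C → rt
Reagents that add atoms: none
Why: Acetic acid-buffered fluoride desilylation removes the primary silyl ether while the near-neutral medium should prevent acyl migration to the benzylic hydroxyl and ionisation of the benzylic alcohol.

## Compound list

1 | 4-methoxybenzaldehyde | COc1ccc(C=O)cc1 | starting material
2 | vinylmagnesium bromide | C=C[Mg]Br | starting material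
3 | rac-1-(4-methoxyphenyl)prop-2-en-1-ol | C=CC(O)c1ccc(OC)cc1 | intermediate
4 | (1R)-1-(4-methoxyphenyl)prop-2-en-1-yl acetate | C=C[C@@H](OC(C)=O)c1ccc(OC)cc1 | intermediate
5 | (1R)-1-(4-methoxyphenyl)prop-2-en-1-ol | C=C[C@@H](O)c1ccc(OC)cc1 | intermediate
6 | methyl 3-hydroxypropanoate | COC(=O)CCO | starting material
7 | methyl 3-[(triisopropylsilyl)oxy]propanoate | COC(=O)CCO[Si](C(C)C)(C(C)C)C(C)C | intermediate
8 | 3-[(triisopropylsilyl)oxy]propanoic acid | OC(=O)CCO[Si](C(C)C)(C(C)C)C(C)C | intermediate
9 | (1R)-1-(4-methoxyphenyl)prop-2-en-1-yl 3-[(triisopropylsilyl)oxy]propanoate | C=C[C@@H](OC(=O)CCO[Si](C(C)C)(C(C)C)C(C)C)c1ccc(OC)cc1 | intermediate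
10 | (Z)-silyl ketene acetal of 9: (1Z)-1-{[(1R)-1-(4-methoxyphenyl)prop-2-en-1-yl]oxy}-3-[(triisopropylsilyl)oxy]-1-[(trimethylsilyl)oxy]prop-1-ene, CH2OSi cis to OSiMe3 | C=C[C@@H](O/C(O[Si](C)(C)C)=C/CO[Si](C(C)C)(C(C)C)C(C)C)c1ccc(OC)cc1 | intermediate (not isolated)
11 | trimethylsilyl (2R,4E)-5-(4-methoxyphenyl)-2-{[(triisopropylsilyl)oxy]methyl}pent-4-enoate | C[Si](C)(C)OC(=O)[C@@H](CO[Si](C(C)C)(C(C)C)C(C)C)C/C=C/c1ccc(OC)cc1 | intermediate (not isolated)
12 | (2R,4E)-5-(4-methoxyphenyl)-2-{[(triisopropylsilyl)oxy]methyl}pent-4-enoic acid | OC(=O)[C@@H](CO[Si](C(C)C)(C(C)C)C(C)C)C/C=C/c1ccc(OC)cc1 | intermediate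
13 | (2R,4E)-N-methoxy-5-(4-methoxyphenyl)-N-methyl-2-{[(triisopropylsilyl)oxy]methyl}pent-4-enamide | CON(C)C(=O)[C@@H](CO[Si](C(C)C)(C(C)C)C(C)C)C/C=C/c1ccc(OC)cc1 | intermediate
14 | 4-bromo-1,2-dimethoxybenzene | COc1ccc(Br)cc1OC | starting material
15 | (3,4-dimethoxyphenyl)magnesium bromide | COc1ccc([Mg]Br)cc1OC | intermediate (not isolated)
16 | (2R,4E)-1-(3,4-dimethoxyphenyl)-5-(4-methoxyphenyl)-2-{[(triisopropylsilyl)oxy]methyl}pent-4-en-1-one | COc1ccc(cc1OC)C(=O)[C@@H](CO[Si](C(C)C)(C(C)C)C(C)C)C/C=C/c1ccc(OC)cc1 | intermediate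
17 | (2R,4E)-1-(3,4-dimethoxyphenyl)-2-(hydroxymethyl)-5-(4-methoxyphenyl)pent-4-en-1-one | COc1ccc(cc1OC)C(=O)[C@@H](CO)C/C=C/c1ccc(OC)cc1 | intermediate
18 | (1S,2R)-1-(3,4-dimethoxyphenyl)-2-[(2E)-3-(4-methoxyphenyl)prop-2-en-1-yl]propane-1,3-diol | OC[C@@H](C/C=C/c1ccc(OC)cc1)[C@H](O)c1ccc(OC)c(OC)c1 | intermediate
19 | (E)-but-2-enal (crotonaldehyde) | C/C=C/C=O | starting material
20 | (2Z)-2-iodobut-2-enal | C/C=C(\I)C=O | intermediate
21 | (2Z)-2-iodobut-2-en-1-ol | C/C=C(\I)CO | intermediate
22 | tert-butyl{[(2Z)-2-iodobut-2-en-1-yl]oxy}dimethylsilane | C/C=C(\I)CO[Si](C)(C)C(C)(C)C | intermediate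
23 | vinyllithium from 22 (lithium in place of iodine, methyl cis to lithium) | C/C=C(\[Li])CO[Si](C)(C)C(C)(C)C | intermediate (not isolated)
24 | (2Z)-2-({[tert-butyl(dimethyl)silyl]oxy}methyl)but-2-enoic acid | C/C=C(/CO[Si](C)(C)C(C)(C)C)C(=O)O | intermediate
25 | mixed anhydride of 24 with 2,4,6-trichlorobenzoic acid | C/C=C(/CO[Si](C)(C)C(C)(C)C)C(=O)OC(=O)c1c(Cl)cc(Cl)cc1Cl | intermediate (not isolated)
26 | (2R,4E)-2-[(S)-(3,4-dimethoxyphenyl)(hydroxy)methyl]-5-(4-methoxyphenyl)pent-4-en-1-yl (2Z)-2-({[tert-butyl(dimethyl)silyl]oxy}methyl)but-2-enoate | C/C=C(/CO[Si](C)(C)C(C)(C)C)C(=O)OC[C@@H](C/C=C/c1ccc(OC)cc1)[C@H](O)c1ccc(OC)c(OC)c1 | intermediate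
27 | (2R,4E)-2-[(S)-(3,4-dimethoxyphenyl)(hydroxy)methyl]-5-(4-methoxyphenyl)pent-4-en-1-yl (2Z)-2-(hydroxymethyl)but-2-enoate | C/C=C(/CO)C(=O)OC[C@@H](C/C=C/c1ccc(OC)cc1)[C@H](O)c1ccc(OC)c(OC)c1 | target

## Step count and risks

Total step count: 17. Longest linear sequence: 11 steps (steps 1, 2, 3, 6, 7, 8, 9, 10, 11, 16, 17).

**Step 7.** Three processes may spoil it. The enolate may expel silyloxide before it is silylated. The 4-methoxybenzylic allylic C–O bond may ionise, which racemises the ester or shifts the acyloxy group. The ketene acetal geometry may be incompletely controlled, which lowers the enantiomeric purity at C2 directly. The fallback is an auxiliary-controlled aldol route that sets out from racemic alcohol 3 and comes back to the route at diol 18. Johnson–Claisen rearrangement of 3 with triethyl orthoacetate and a trace of propionic acid at 140 °C should give ethyl (4E)-5-(4-methoxyphenyl)pent-4-enoate F1. Saponification with LiOH gives (4E)-5-(4-methoxyphenyl)pent-4-enoic acid F2. Activation with pivaloyl chloride and Et3N and acylation of lithiated (S)-4-benzyloxazolidin-2-one gives (4S)-4-benzyl-3-[(4E)-5-(4-methoxyphenyl)pent-4-enoyl]-1,3-oxazolidin-2-one F3. An Evans syn-aldol reaction (Bu2BOTf, i-Pr2NEt, CH2Cl2, −78 → 0 °C) with 3,4-dimethoxybenzaldehyde should then set both centres at once and give (4S)-4-benzyl-3-{(2S,4E)-2-[(S)-(3,4-dimethoxyphenyl)(hydroxy)methyl]-5-(4-methoxyphenyl)pent-4-enoyl}-1,3-oxazolidin-2-one F4. Reductive removal of the auxiliary with LiBH4 in wet Et2O delivers 18.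

**Step 11.** Chelation may be incomplete, so that hydride also enters from the other face. The β-hydroxy ketone made in step 10 may also epimerise at C2 by enolisation, or suffer retro-aldol cleavage or dehydration, before it is reduced. The fallback uses reagent control on the silyl ether and avoids the free β-hydroxy ketone: it sets out from ketone 16 and comes back at diol 18. Reduction of 16 with BH3·SMe2 and 2-methyl-CBS-oxazaborolidine (the B-methyl oxazaborolidine of α,α-diphenylprolinol) of the required handedness in THF at −20 °C, with the aryl ring acting as the large group, should give (1S,2R,4E)-1-(3,4-dimethoxyphenyl)-5-(4-methoxyphenyl)-2-{[(triisopropylsilyl)oxy]methyl}pent-4-en-1-ol F5. Bu4NF in THF then removes the silyl ether to give 18.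

**Step 16.** Activation of the carboxyl group may isomerise the Z double bond of the acyl unit to E, the benzylic hydroxyl may also be acylated, and the acyl group may migrate between the two hydroxyls. The fallback activates the alcohol and not the acid: it sets out from diol 18 and acid 24 and comes back at ester 26. A Mitsunobu esterification (PPh3, diisopropyl azodicarboxylate, THF, 0 °C) makes the carboxylate of 24 displace the oxyphosphonium of the primary hydroxyl, so the acid is never activated. It passes through no compound outside the compound list (entry F0).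

## Further compounds

F1 | step 7 | ethyl (4E)-5-(4-methoxyphenyl)pent-4-enoate | CCOC(=O)CC/C=C/c1ccc(OC)cc1
F2 | step 7 | (4E)-5-(4-methoxyphenyl)pent-4-enoic acid | OC(=O)CC/C=C/c1ccc(OC)cc1
F3 | step 7 | (4S)-4-benzyl-3-[(4E)-5-(4-methoxyphenyl)pent-4-enoyl]-1,3-oxazolidin-2-one | O=C(CC/C=C/c1ccc(OC)cc1)N1[C@@H](Cc2ccccc2)COC1=O
F4 | step 7 | (4S)-4-benzyl-3-{(2S,4E)-2-[(S)-(3,4-dimethoxyphenyl)(hydroxy)methyl]-5-(4-methoxyphenyl)pent-4-enoyl}-1,3-oxazolidin-2-one | O=C(N1[C@@H](Cc2ccccc2)COC1=O)[C@@H](C/C=C/c1ccc(OC)cc1)[C@H](O)c1ccc(OC)c(OC)c1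
F5 | step 11 | (1S,2R,4E)-1-(3,4-dimethoxyphenyl)-5-(4-methoxyphenyl)-2-{[(triisopropylsilyl)oxy]methyl}pent-4-en-1-ol | CC(C)[Si](OC[C@@H](C/C=C/c1ccc(OC)cc1)[C@H](O)c1ccc(OC)c(OC)c1)(C(C)C)C(C)C
F0 | step 16 | none | none
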